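**Assumptions:** The target has no stereocentres (it is achiral), so there is no enantiomer to control. Luteolin is treated as a commercial bulk starting material. The product is isolated as the free hydrogen sulfate, as drawn, after H⁺ exchange.

## Retrosynthetic overview

1. Target ⇐ one-pot reductive unmasking of a 7-O-(trichloroethyl) sulfate, a 6-O-benzyl ether and a 3',4'-O-diphenylmethylene ketal.
2. The 7-O–S bond ⇐ sulfation of the only reactive phenol (7-OH; the 5-OH is chelated to C4=O) of a 6-benzyloxy-5,7-diol.
3. Key strategy: the C6–O bond ⇐ late-stage C6–H oxygenation of the luteolin core (5-OH-directed C6 iodination, then Cu-catalysed C–O coupling with BnOH), instead of building a 5,6,7-trioxygenated A ring de novo.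
4. The 7-O-allyl ether and the B-ring ketal ⇐ luteolin, using innate OH reactivity (catechol ketalisation; 7-OH ≫ 5-OH).
5. Ring order: rings A, C and B are bought intact in luteolin and no skeletal ring is formed. Only a temporary 1,3-dioxole ring is made in step 1 and removed in step 7.

## Route

**Step 1**
Reactants: 1 luteolin; 2 dichlorodiphenylmethane
Product: 3, 3',4'-O-diphenylmethylene-luteolin [2-(2,2-diphenyl-1,3-benzodioxol-5-yl)-5,7-dihydroxy-4H-chromen-4-one]
Conditions: Ph2CCl2 (1.5 eq), Ph2O, 175 °C, 30 min, N2
Reagents that add atoms: dichlorodiphenylmethane, ClC(Cl)(c1ccccc1)c1ccccc1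
Why: Catechol ketalisation – only the ortho-dihydroxy B ring can close the five-membered 2,2-diphenyl-1,3-dioxole (loss of 2 HCl), while the meta-related 5,7-OH pair cannot.

**Step 2**
Reactants: 3; 4 allyl bromide
Product: 5, 7-(allyloxy)-2-(2,2-diphenyl-1,3-benzodioxol-5-yl)-5-hydroxy-4H-chromen-4-one
Conditions: allyl bromide (1.1 eq), K2CO3 (1.2 eq), DMF, rt
Reagents that add atoms: allyl bromide, C=CCBr
Why: Williamson etherification – the acidic 7-OH (a vinylogous acid) is alkylated selectively because the 5-OH is hydrogen-bonded to the C4 carbonyl and unreactive under mild base.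

**Step 3**
Reactants: 5; 6 N-iodosuccinimide
Product: 7, 7-(allyloxy)-2-(2,2-diphenyl-1,3-benzodioxol-5-yl)-5-hydroxy-6-iodo-4H-chromen-4-one
Conditions: NIS (1.05 eq), DMF, 0 °C → rt, dark
Reagents that add atoms: N-iodosuccinimide, O=C1CCC(=O)N1I
Why: Electrophilic aromatic iodination – in 5-hydroxy-7-alkoxyflavones the chelated free 5-OH directs ortho to C6 (C8 is favoured only when O5 is alkylated), and neutral NIS does not touch the allyl alkene or the less electron-rich benzodioxole.

**Step 4**
Reactants: 7; 8 benzyl alcohol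
Product: 9, 7-(allyloxy)-6-(benzyloxy)-2-(2,2-diphenyl-1,3-benzodioxol-5-yl)-5-hydroxy-4H-chromen-4-one
Conditions: BnOH (5 eq), CuI (20 mol%), 3,4,7,8-Me4-phenanthroline (40 mol%), Cs2CO3 (2.5 eq), PhMe, 100 °C, Ar
Reagents that add atoms: benzyl alcohol, OCc1ccccc1
Why: Ullmann-type Cu-catalysed C–O coupling of an aryl iodide with a primary alcohol – the ortho 5-phenoxide assists copper (as in the classical Cu/alkoxide alcoholysis of 6- and 8-haloflavones), and Cu, unlike Pd, leaves the ortho O-allyl group alone (o-allyloxy aryl iodides couple without cyclisation under Cu/phenanthroline).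

**Step 5**
Reactants: 9
Product: 10, 6-(benzyloxy)-2-(2,2-diphenyl-1,3-benzodioxol-5-yl)-5,7-dihydroxy-4H-chromen-4-one
Conditions: Pd(PPh3)4 (5 mol%), morpholine (5 eq), THF, rt
Reagents that add atoms: none
Why: Tsuji–Trost deallylation – Pd(0) ionises the allyl aryl ether to π-allyl-Pd and the stabilised 7-phenoxide, morpholine traps the allyl group, and the benzyl ether and ketal are inert (no aryl halide remains).

**Step 6**
Reactants: 10; 11 2,2,2-trichloroethyl chlorosulfate
Product: 12, 6-(benzyloxy)-2-(2,2-diphenyl-1,3-benzodioxol-5-yl)-5-hydroxy-4-oxo-4H-chromen-7-yl 2,2,2-trichloroethyl sulfate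
Conditions: Cl3CCH2OSO2Cl (1.3 eq), Et3N (1.5 eq), DMAP (0.5 eq), THF, 0 °C → rt
Reagents that add atoms: 2,2,2-trichloroethyl chlorosulfate, ClS(=O)(=O)OCC(Cl)(Cl)Cl
Why: O-Sulfation as a protected sulfate diester – the 7-OH is the only nucleophilic phenol (5-OH chelated, all others masked), and the neutral trichloroethyl diester can be purified on silica.

**Step 7**
Reactants: 12
Product: 13, 6-hydroxyluteolin 7-sulfate [2-(3,4-dihydroxyphenyl)-5,6-dihydroxy-4-oxo-4H-chromen-7-yl hydrogen sulfate]
Conditions: 10% Pd/C, HCO2NH4 (8 eq), then H2 (1 atm), MeOH/THF, rt; filter; Dowex 50W (H⁺), 0 °C; lyophilise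
Reagents that add atoms: none
Why: Global reductive deprotection – Pd/formate cleaves the trichloroethyl sulfate ester to the sulfate monoester, and catalytic hydrogenolysis removes the benzyl ether (as toluene) and the diphenylmethylene ketal (as Ph2CH2), while the buffered medium preserves the aryl sulfate and the flavone C2=C3 bond resists reduction at rt.

## Compound list

1 | Luteolin | O=c1cc(-c2ccc(O)c(O)c2)oc2cc(O)cc(O)c12 | starting material
2 | Dichlorodiphenylmethane | ClC(Cl)(c1ccccc1)c1ccccc1 | starting material
3 | 3',4'-O-Diphenylmethylene-luteolin | O=c1cc(-c2ccc3c(c2)OC(c2ccccc2)(c2ccccc2)O3)oc2cc(O)cc(O)c12 | intermediate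
4 | Allyl bromide | C=CCBr | starting material
5 | 7-O-Allyl-3',4'-O-diphenylmethylene-luteolin | O=c1cc(-c2ccc3c(c2)OC(c2ccccc2)(c2ccccc2)O3)oc2cc(OCC=C)cc(O)c12 | intermediate
6 | N-Iodosuccinimide | O=C1CCC(=O)N1I | starting material
7 | 7-O-Allyl-6-iodo-3',4'-O-diphenylmethylene-luteolin | O=c1cc(-c2ccc3c(c2)OC(c2ccccc2)(c2ccccc2)O3)oc2cc(OCC=C)c(I)c(O)c12 | intermediate
8 | Benzyl alcohol | OCc1ccccc1 | starting material
9 | 7-O-Allyl-6-benzyloxy-3',4'-O-diphenylmethylene-luteolin | O=c1cc(-c2ccc3c(c2)OC(c2ccccc2)(c2ccccc2)O3)oc2cc(OCC=C)c(OCc3ccccc3)c(O)c12 | intermediate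
10 | 6-Benzyloxy-3',4'-O-diphenylmethylene-luteolin (5,7-diol) | O=c1cc(-c2ccc3c(c2)OC(c2ccccc2)(c2ccccc2)O3)oc2cc(O)c(OCc3ccccc3)c(O)c12 | intermediate
11 | 2,2,2-Trichloroethyl chlorosulfate | ClS(=O)(=O)OCC(Cl)(Cl)Cl | starting material
12 | 7-O-(2,2,2-Trichloroethoxysulfonyl)-6-benzyloxy-3',4'-O-diphenylmethylene-luteolin | O=c1cc(-c2ccc3c(c2)OC(c2ccccc2)(c2ccccc2)O3)oc2cc(OS(=O)(=O)OCC(Cl)(Cl)Cl)c(OCc3ccccc3)c(O)c12 | intermediate
13 | 6-Hydroxyluteolin 7-sulfate | O=c1cc(-c2ccc(O)c(O)c2)oc2cc(OS(=O)(=O)O)c(O)c(O)c12 | target

## Summary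

Total steps: 7. Longest linear sequence: 7 (fully linear from luteolin).

Three steps most likely to fail, each with a fallback that changes the approach:

1. **Step 4 (Cu-catalysed C–O coupling on the di-ortho-substituted 6-iodide).** Risks are protodeiodination, slow coupling, and base-induced pyranone ring-opening and reclosure (Wessely–Moser type) that would scramble C6 to C8. Fallback: form the C6–O bond by C–B oxidation instead. Carry the 7-OH as a MOM ether in place of allyl (allyl is not Pd-compatible next to the iodide). Then run Miyaura borylation (B2pin2, Pd(dppf)Cl2, KOAc), oxidise with NaBO3 to the 6-phenol, and benzylate the 6-OH selectively (BnBr, K2CO3; the chelated 5-OH is inert).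

2. **Step 3 (C6 versus C8 iodination).** Risks are C8 attack or di-iodination. Fallback: drop the late-stage C–H functionalisation and build compound 10 de novo with the C6 oxygen in place and regiochemistry fixed by symmetry. Prepare 4-benzyloxy-3,5-bis(methoxymethoxy)phenol from 3,4,5-trihydroxybenzaldehyde (4-O-benzylation, 2 × MOM, Dakin oxidation) and ortho-iodinate it. Then close the pyranone ring by Pd-catalysed carbonylative Sonogashira annulation (CO, Et2NH) with 5-ethynyl-2,2-diphenyl-1,3-benzodioxole, and remove the MOM groups to reach 10.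

3. **Step 7 (three-fold reductive unmasking).** Risks are incomplete ketal hydrogenolysis, partial C2=C3 reduction, and sulfate loss from the HCl released on trichloroethyl cleavage or on acidic ion exchange. Fallback: give up the protected-diester concept. Sulfate 10 directly with SO3·NMe3, isolate the base-stable tetrabutylammonium aryl sulfate monoester, and hydrogenolyse that salt under neutral conditions (Pd(OH)2/C, H2, MeOH/THF/H2O). If the ketal still resists, carry the B-ring catechol as two benzyl ethers from the start. Keep the product as its ammonium or sodium salt until a brief cold H⁺ exchange.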